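## Structural features

The target is a heptaphenol of the resveratrol-trimer type built on a dibenzo-fused cycloheptene. Benzene ring B (carbons a1 to a6) and benzene ring C (b1 to b6) are joined on one side through the sp3 methine C8b (a6–C8b–b1) and on the other through the alkene C8a(H)=C7a (a1–C8a, C7a–b6); C7a carries a 4-hydroxyphenyl ring (ring A). Two trans-2-aryl-2,3-dihydrobenzofurans are fused on. On ring B the oxygen on a5 closes through C7b (4-hydroxyphenyl) onto C8b, so C8b belongs to both the five- and the seven-membered ring. On ring C the oxygen on b5 closes through C7c (4-hydroxyphenyl) onto C8c (3,5-dihydroxyphenyl), which sits on b4. The four stereocentres form two adjacent pairs, C7b/C8b (S,S) and C7c/C8c (R,R); the pairs are separated by the whole of ring C, cannot direct each other, and have opposite local sense. Fragile elements are the benzylic aryl-ether bonds C7b–O and C7c–O (ionised by acid), the triply activated C8b–H, the resorcinol-type rings (attacked by electrophilic halogen) and the triaryl alkene. The real difficulties are the fully substituted ring C, whose positions b2 and b6 are electronically alike, the absolute control of two remote stereo pairs, and the release of seven phenols without opening a dihydrofuran. The key step exploits ring B: it is a 1,3-dioxygenated benzene whose a1 and a6 are also members of the cycloheptene and whose oxygen on a5 lies peri to C8b. A C8b ketone with an a6=a1 double bond therefore maps ring B onto the adduct of a 1,1,3-trioxygenated butadiene (a2 to a5) with that enone.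

## Logic of the disconnections

40 to 39: seven O–CH2Ph bonds are cut. Benzyl ethers fall to BCl3 with a cation scavenger at −78 °C, whereas methyl ethers would need BBr3 near room temperature, which endangers C7b–O and C7c–O. The demand is that every phenol, including the one on a3, travels as a benzyl ether.

39 to 35 and 37: C8b–C7b and O–C7b are cut in a [4+1] sense. Both stereocentres of ring B's dihydrofuran disappear and C8b returns to an electrophilic carbon. The forward step must be reagent-controlled, because the C7c/C8c pair is too remote to help.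

35 to 33 to 32: the C8b–S bond and the C8b–H bond lead back to the C8b ketone, and the benzyl ether on a3 to the free resorcinol. The forward steps need a selective benzylation (the a5 hydroxyl is chelated) and a reduction that stops at the carbinol.

32 to 28 and 30: a1–a2 and a5–a6 are cut and ring B is removed as a four-carbon diene. This takes away a whole arene and leaves a tricyclic bromo dienone. The forward step needs regio- and periselective cycloaddition and loss of HBr although H and Br are cis in the adduct. For this reason the diene is chosen with a silyloxy group on the future a3, and a base-mediated aromatisation is planned.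

28 to 25 to 23: the a6=a1 unsaturation and both C–Br bonds are traced back to the saturated ketone. Bromine has to be delivered to an enol derivative, not by free electrophilic bromination, because three resorcinol-type rings are present.

23 to 22: C7a=C8a is cut (ring-closing metathesis). The ring geometry then fixes the alkene geometry. The forward step must engage a 1,1-diarylethylene.

22 to 20 (with 21) to 19: C8b–a6 is cut; the benzoate carbon becomes C8b by way of the N-methoxy-N-methyl amide.

19 to 14 and 16 (16 from 15): b6–C7a is cut as a cross-coupling. The halogen on b6 is therefore needed before the 3,5-dialkoxyphenyl ring exists.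

14 to 9 and 12 (12 from 10 and 11): C8c–C7c and O–C7c are cut in a [4+1] sense; 12 must set the absolute configuration.

9 to 5 and 6: the C8c–aryl bond is cut back to an aldehyde and an aryl Grignard reagent; the sulfone is the storable form of the quinone methide.

5 to 4 to 3 to 2 to 1: functional-group changes on a symmetric benzoate. Bromine enters at b6 while b2 and b6 are still equivalent, and the two oxygens are told apart afterwards by their different crowding next to the formyl group.

30 from 29 and 37 from 36 and 11 are single operations on purchasable materials.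

## Other disconnections considered

Alternative 1: The cut is the C8c–b4 bond of the ring-C dihydrofuran, formed by contraction of a chromanone. Flavanone A1 is treated with PhI(OAc)2 and H2SO4 in trimethyl orthoformate. The enol ether is attacked by the trivalent iodine at C8c, the ring-C carbon b4 shifts from the ketal carbon to C8c with loss of PhI, and the trans ester A2 results.
- In favour: the rearrangement class is well documented, the C7c centre of A1 is carried through and directs the trans arrangement, and no stoichiometric chiral reagent is needed for this ring.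
- Against here: A2 has a methoxycarbonyl group on C8c where the target has the 3,5-dihydroxyphenyl ring, so that arene must be built from the ester carbon or brought in by decarboxylative arylation with C8c set again.
- Against here: b1 carries oxygen where C8b must be attached and b6 is still C–H, so a triflate carbonylation and an unresolved b6/b2 choice remain.
- Against here: the electron-rich 4-methoxyphenyl group on C7c can migrate in competition with b4, and the acidic medium can open the pyranone and erode C7c.
- Comparison: on structure it covers only one dihydrofuran and leaves the seven-membered ring and ring B open. On mechanism it is the better plan for that ring, since substrate control from one centre replaces the reagent control of step 7. On step economy it is worse for this target, because at least three corrective operations on ring C follow.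

Alternative 2: The cut is a6–C8b together with O–C7b, so that the cycloheptene and the ring-B dihydrofuran close in one palladium-mediated operation. Zerovalent palladium inserts into the a6–I bond of A3, the aryl palladium adds 7-exo to C8b of the (E)-stilbene, and the a5 phenoxide closes on C7b to give A4.
- In favour: every arene is preformed, ring B is not grown, and two rings, two bonds and both C7b/C8b centres arise together. Syn addition to an E-alkene followed by C–O bond formation with retention should give the trans ring. On step economy this is clearly the better plan, and it needs no untested dienophile.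
- Against: the benzylic palladium on C7b has a freely rotating β-hydrogen on C8b, so β-hydride elimination to a triarylethylene competes with C–O bond formation. That oxyarylation is secure mainly for cyclic alkenes.
- Against: 7-exo insertion by an aryl palladium flanked by hydroxyl and a cis-styryl group is slow, and 8-endo closure competes.
- Against: the face of the stilbene is chosen only by the remote C7c/C8c pair, and A3 needs a geometrically pure triarylethylene.
- Against: A4 is a heptamethyl ether, whose cleavage exposes two benzylic aryl ethers to BBr3.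
- Comparison: on structure it is the equal of the chosen plan (A4 is the methyl analogue of 39). On mechanism and stereocontrol it is weaker at the C–O-forming stage. On step economy it is better.

Alternative 3: The cut is C8b–b1 together with C7a–b6, the two bonds that tie ring C to the seven-membered ring. CsF releases the aryne from silyl triflate A5; the enolate carbon C8b of β-keto ester A6 adds at b1, the aryl anion at b6 closes on the ketone C7a, and the cyclobutoxide fragments to the ring-expanded keto ester A7.
- In favour: it is convergent and ring B is preformed. The oxygen on b5 steers the nucleophile to b1. Acyl-alkylation of cyclic β-keto esters is an established reaction, so on mechanistic precedent this plan is the better of the two.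
- In favour: the C7a ketone is ready for aryl introduction, and the ester carbon could become C7b.
- Against: A5 needs silyl and triflate groups on b6 and b1 of the chiral dihydrofuran, so the b6/b2 problem returns and b1 must start as a phenol.
- Against: C8b epimerises through the enol, and the later C7b/C8b pair would be set only under thermodynamic trans control, with no control relative to C7c/C8c.
- Against: O-arylation and simple α-arylation without insertion compete.
- Comparison: on structure it reaches a comparable tricyclic-plus-ring-B stage with fewer ring-forming steps. On stereocontrol it is weaker than step 20. On step economy it is equal or slightly better.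

Key step: step 16

Assumption: the sense of induction of the isothiocineole-derived ylides is taken from their benzylidene transfer to aldehydes, and alkylation of the sulfide is taken to occur on the exo lone pair of sulfur; if the sense proves opposite, salts 12 and 37 change places and nothing else changes.

Step 1
Reactants: 1 methyl 4-bromo-3,5-dihydroxybenzoate
Product: 2 methyl 3,5-bis(benzyloxy)-4-bromobenzoate
Conditions: BnBr, K2CO3, DMF, 60 °C
Reagents that add atoms: benzyl bromide, BrCc1ccccc1
Why: Williamson etherification of two equivalent phenols; the methyl ester is inert to carbonate.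

Step 2
Reactants: 2 methyl 3,5-bis(benzyloxy)-4-bromobenzoate
Product: 3 methyl 3,5-bis(benzyloxy)-4-formylbenzoate
Conditions: iPrMgCl·LiCl, THF, −15 °C; DMF, −15 → 0 °C; aq. NH4Cl
Reagents that add atoms: N,N-dimethylformamide, CN(C)C=O
Why: Bromine–magnesium exchange, helped by two ortho alkoxy groups and the para ester, then formylation of the aryl Grignard reagent; the doubly flanked arylmagnesium is too hindered to attack the ester at this temperature.

Step 3
Reactants: 3 methyl 3,5-bis(benzyloxy)-4-formylbenzoate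
Product: 4 methyl 3,5-bis(benzyloxy)-2-bromo-4-formylbenzoate
Conditions: NBS (1.05 equiv), CF3CO2H (cat.), MeCN, 40 °C
Reagents that add atoms: N-bromosuccinimide, O=C1CCC(=O)N1Br
Why: Electrophilic aromatic bromination; the only activated positions (ortho to one benzyloxy group, para to the other) are equivalent by symmetry, so the future b6 is marked without a regiochemical choice and before any resorcinol-type side ring is present.

Step 4
Reactants: 4 methyl 3,5-bis(benzyloxy)-2-bromo-4-formylbenzoate
Product: 5 methyl 5-(benzyloxy)-2-bromo-4-formyl-3-hydroxybenzoate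
Conditions: BCl3 (1.0 equiv), CH2Cl2, −78 °C; aq. NaHCO3
Reagents that add atoms: none
Why: Chelation-assisted ether cleavage ortho to the formyl group; of the two ortho benzyl ethers the one wedged between bromine and formyl is twisted out of conjugation and more basic, so it should be cleaved first, and one equivalent of BCl3 stops the reaction at the mono-phenol.

Step 5
Reactants: 5 methyl 5-(benzyloxy)-2-bromo-4-formyl-3-hydroxybenzoate; 6 1,3-bis(benzyloxy)-5-bromobenzene
Product: 9 methyl 5-(benzyloxy)-4-{[3,5-bis(benzyloxy)phenyl](4-methylbenzenesulfonyl)methyl}-2-bromo-3-hydroxybenzoate (racemic), via aryl Grignard reagent 7 (not isolated), via benzhydrol 8 (not isolated)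
Conditions: 6 (2.3 equiv), Mg, THF, 40 °C; then 5, THF, −78 → 0 °C; aq. NH4Cl; crude 8, p-TolSO2H, CH2Cl2, 25 °C
Reagents that add atoms: 4-methylbenzenesulfinic acid, Cc1ccc(cc1)S(=O)O
Why: Grignard addition to the aldehyde (the first equivalent deprotonates the phenol; ester and aryl bromide are untouched at low temperature), then ionisation of the ortho-hydroxy benzhydrol and capture by sulfinate at sulfur. The sulfone releases the ortho-quinone methide under base; its stereocentre is racemic and is erased in step 7.

Step 6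
Reactants: 10 (1S,4S,5S)-4,7,7-trimethyl-6-thiabicyclo[3.2.1]octane (isothiocineole); 11 [4-(benzyloxy)phenyl]methanol
Product: 12 (1S,4S,5S,6S)-6-[4-(benzyloxy)benzyl]-4,7,7-trimethyl-6-thiabicyclo[3.2.1]octan-6-ium tetrafluoroborate
Conditions: HBF4·OEt2, CH2Cl2, 0 → 25 °C
Reagents that add atoms: tetrafluoroboric acid (diethyl ether complex), [H+].F[B-](F)(F)F
Why: Alkylation of the sulfide by the 4-alkoxybenzyl cation formed from the alcohol; attack on the exposed exo lone pair should give one sulfonium diastereomer.

Step 7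
Reactants: 9 the sulfone of step 5; 12 the (1S,4S,5S,6S) sulfonium salt
Product: 14 methyl (2R,3R)-4-(benzyloxy)-2-[4-(benzyloxy)phenyl]-3-[3,5-bis(benzyloxy)phenyl]-7-bromo-2,3-dihydro-1-benzofuran-6-carboxylate, via ortho-quinone methide 13 (not isolated)
Conditions: 12 (1.3 equiv), Cs2CO3, CH2Cl2, −20 → 25 °C
Reagents that add atoms: none
Why: Formal [4+1] annulation of an ortho-quinone methide with a sulfonium ylide: the ylide carbon adds to C8c and the phenoxide displaces the sulfide at C7c with inversion. The anti betaine leads to the trans ring, the ylide face fixed by the bicyclic sulfide sets C7c (R), and C8c (R) follows from the trans closure.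

Step 8
Reactants: 15 1-[4-(benzyloxy)phenyl]ethan-1-one
Product: 16 1-[4-(benzyloxy)phenyl]ethenyl trifluoromethanesulfonate
Conditions: KN(SiMe3)2, THF, −78 °C; PhNTf2, −78 → 0 °C
Reagents that add atoms: N-phenylbis(trifluoromethanesulfonimide), O=S(=O)(N(c1ccccc1)S(=O)(=O)C(F)(F)F)C(F)(F)F
Why: O-sulfonylation of the only possible enolate of a methyl aryl ketone.

Step 9
Reactants: 14 the bromo dihydrobenzofuran ester; 16 the enol triflate
Product: 19 methyl (2R,3R)-4-(benzyloxy)-2-[4-(benzyloxy)phenyl]-7-{1-[4-(benzyloxy)phenyl]ethenyl}-3-[3,5-bis(benzyloxy)phenyl]-2,3-dihydro-1-benzofuran-6-carboxylate, via aryl Grignard reagent 17 (not isolated), via arylzinc chloride 18 (not isolated)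
Conditions: iPrMgCl·LiCl, THF, −30 °C; ZnCl2, −30 → 0 °C; then 16, Pd(OAc)2, SPhos, THF, 25 → 50 °C
Reagents that add atoms: none
Why: Bromine–magnesium exchange accelerated by the ortho ester, transmetalation to zinc and Negishi coupling with the alkenyl triflate; the conditions are free of base, so the C8c–H para to the ester is not at risk.

Step 10
Reactants: 19 the 1,1-diarylethylene ester
Product: 20 (2R,3R)-4-(benzyloxy)-2-[4-(benzyloxy)phenyl]-7-{1-[4-(benzyloxy)phenyl]ethenyl}-3-[3,5-bis(benzyloxy)phenyl]-N-methoxy-N-methyl-2,3-dihydro-1-benzofuran-6-carboxamide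
Conditions: MeNH(OMe)·HCl, iPrMgCl, THF, −20 → 0 °C
Reagents that add atoms: N,O-dimethylhydroxylamine hydrochloride, CNOC.Cl
Why: Aminolysis of the ester by the magnesium amide to the Weinreb amide.

Step 11
Reactants: 20 the Weinreb amide; 21 but-3-en-1-ylmagnesium bromide
Product: 22 1-[(2R,3R)-4-(benzyloxy)-2-[4-(benzyloxy)phenyl]-7-{1-[4-(benzyloxy)phenyl]ethenyl}-3-[3,5-bis(benzyloxy)phenyl]-2,3-dihydro-1-benzofuran-6-yl]pent-4-en-1-one
Conditions: THF, 0 °C; aq. NH4Cl
Reagents that add atoms: none
Why: Weinreb ketone synthesis; the magnesium chelate prevents a second addition and the benzoate carbon becomes C8b.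

Step 12
Reactants: 22 the pentenoyl ketone
Product: 23 (2R,3R)-4-(benzyloxy)-2,10-bis[4-(benzyloxy)phenyl]-3-[3,5-bis(benzyloxy)phenyl]-2,3,7,8-tetrahydro-6H-cyclohepta[g][1]benzofuran-6-one (C8b ketone, a6 and a1 as CH2, C8a=C7a)
Conditions: second-generation Grubbs catalyst RuCl2(=CHPh)(PCy3)(H2IMes) (10 mol %), toluene (high dilution), 90 °C, argon sparge
Reagents that add atoms: none
Why: Ring-closing metathesis; the alkylidene forms at the terminal alkene and closes onto the 1,1-diarylethylene, giving the trisubstituted C7a=C8a bond whose geometry is fixed by the ring.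

Step 13
Reactants: 23 the benzosuberenone
Product: 25 the 7-bromo derivative of 23 (bromine on a6, both epimers), via silyl enol ether 24 (not isolated)
Conditions: LiN(SiMe3)2, Me3SiCl, THF, −78 °C; then NBS, THF, −78 °C
Reagents that add atoms: N-bromosuccinimide, O=C1CCC(=O)N1Br
Why: Kinetic enolisation at a6 (the only α-CH2) with internal silyl trapping, then bromination of the silyl enol ether, which is far more nucleophilic than the aryl ethers at −78 °C; the new centre is lost in step 14.

Step 14
Reactants: 25 the α-bromo ketone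
Product: 28 (2R,3R)-4-(benzyloxy)-2,10-bis[4-(benzyloxy)phenyl]-3-[3,5-bis(benzyloxy)phenyl]-7-bromo-2,3-dihydro-6H-cyclohepta[g][1]benzofuran-6-one (bromobenzotropone: C8b=O, Br on a6, a6=a1, C8a=C7a), via bromo silyl enol ether 26 (not isolated), via gem-dibromide 27 (not isolated)
Conditions: LiN(SiMe3)2, Me3SiCl, THF, −78 °C; NBS, −78 °C; then DBU, −78 → 25 °C
Reagents that add atoms: N-bromosuccinimide, O=C1CCC(=O)N1Br
Why: Second α-bromination through the bromo silyl enol ether, then E2 dehydrobromination across a6–a1 (an a1 hydrogen anti to one bromine is available); this is the classical dibromination–dehydrobromination route to α-bromo dienones.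

Step 15
Reactants: 29 methyl (2E)-3-[(trimethylsilyl)oxy]but-2-enoate
Product: 30 1-methoxy-1,3-bis[(trimethylsilyl)oxy]buta-1,3-diene
Conditions: LiN(iPr)2, THF, −78 °C; Me3SiCl, −78 → 0 °C
Reagents that add atoms: chlorotrimethylsilane, C[Si](C)(C)Cl
Why: γ-Deprotonation of the vinylogous ester and O-silylation of the dienolate; the ketene-acetal geometry is immaterial.

Step 16
Reactants: 28 the bromobenzotropone; 30 1-methoxy-1,3-bis[(trimethylsilyl)oxy]buta-1,3-diene
Product: 32 the resorcinol-type dibenzosuberenone (ring B with OH on a3 and a5, C8b ketone, C8a(H)=C7a[4-(benzyloxy)phenyl], ring C with benzyloxy on b3 and the (7cR,8cR)-dihydrofuran), via cycloadduct 31 (not isolated)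
Conditions: 30 (3 equiv), toluene, 25 → 80 °C; then DBU, MeOH/THF, 0 → 25 °C; then 1 M HCl
Reagents that add atoms: none
Why: Proposed new method: the HOMO of 30 (largest coefficient at the CH2 terminus) should combine with the LUMO of the α-bromo enone of 28 (largest at the β-carbon a1) in a normal-demand, asynchronous [4+2] cycloaddition, the CH2 terminus bonding to a1 and the ketene-acetal carbon to the bromine-bearing a6, so that both new bonds (a1–a2 and a5–a6) form in one six-membered transition state and ring B closes as the cis-fused cyclohexene 31. DBU in methanol then removes the silyl groups, the acetal carbon collapses to a carbonyl group, HBr is lost and the dienone enolises to the resorcinol 32, whose a5 hydroxyl is hydrogen-bonded to the C8b ketone. Because H on a1 and Br on a6 are cis in 31, an anti-periplanar E2 is not open to the adduct itself; HBr should leave either by an E1cB-like syn elimination of the doubly allylic a1–H or, after retro-Claisen opening of the 2-bromo-1,3-diketone to the open-chain conjugate adduct, by ordinary anti elimination and Claisen re-closure, and both paths end at 32. The closest known reaction type is the regioselective cycloaddition–aromatisation of 1,1,3-trioxygenated butadienes with 2-halo-quinones and α-halo enones; a bromobenzotropone has not been used as the 2π partner. No stereocentre is created for the product: the sp3 centres a1, a5 and a6 of 31 vanish on aromatisation, and the C7c/C8c pair carries no hydrogen acidic enough for DBU. The step needs regioselectivity, which the polarisation of the enone and the bromine on a6 should secure (the ketene-acetal oxygen ends on a5, peri to C8b), and site- and periselectivity, which the substrate supports because benzo-fusion of ring C confines the tropone to a linear dienone, the aryl group on C7a shields the γ,δ-bond, and higher-order modes across C8b/b1 would dearomatise ring C. The bromine both lowers the LUMO of the a6=a1 bond and is the leaving group, so no oxidant is needed.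

Step 17
Reactants: 32 the resorcinol-type dibenzosuberenone
Product: 33 the same dibenzosuberenone with benzyloxy on a3 and free OH on a5
Conditions: BnBr (1.05 equiv), K2CO3, acetone, 50 °C
Reagents that add atoms: benzyl bromide, BrCc1ccccc1
Why: Williamson etherification of the more acidic, unchelated hydroxyl para to the acyl-bearing carbon; the a5 hydroxyl is tied up in a hydrogen bond to the C8b ketone and stays free.

Step 18
Reactants: 33 the a3-O-benzyl ketone
Product: 35 the C8b (4-methylbenzenesulfonyl) derivative (sulfone on C8b, OH on a5; both C8b epimers), via carbinol 34 (not isolated)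
Conditions: NaBH4, THF/MeOH, 0 °C; aq. NH4Cl; crude 34, p-TolSO2H, CH2Cl2, 0 → 25 °C
Reagents that add atoms: 4-methylbenzenesulfinic acid, Cc1ccc(cc1)S(=O)O
Why: Hydride reduction of the diaryl ketone, then ionisation of the carbinol (a cation stabilised as a dibenzotropylium and by the ortho hydroxyl) and capture by sulfinate, which stores the ortho-quinone methide in a base-releasable form; the cold, short reduction limits over-reduction to the methylene compound.

Step 19
Reactants: 36 (1R,4R,5R)-4,7,7-trimethyl-6-thiabicyclo[3.2.1]octane (isothiocineole); 11 [4-(benzyloxy)phenyl]methanol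
Product: 37 (1R,4R,5R,6R)-6-[4-(benzyloxy)benzyl]-4,7,7-trimethyl-6-thiabicyclo[3.2.1]octan-6-ium tetrafluoroborate
Conditions: HBF4·OEt2, CH2Cl2, 0 → 25 °C
Reagents that add atoms: tetrafluoroboric acid (diethyl ether complex), [H+].F[B-](F)(F)F
Why: Same S-alkylation as in step 6, in the enantiomeric series.

Step 20
Reactants: 35 the C8b sulfone; 37 the (1R,4R,5R,6R) sulfonium salt
Product: 39 the hepta-O-benzyl ether of the target, (7bS,8bS,7cR,8cR), via ortho-quinone methide 38 (not isolated)
Conditions: 37 (1.3 equiv), Cs2CO3, CH2Cl2, −20 → 25 °C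
Reagents that add atoms: none
Why: Formal [4+1] annulation as in step 7: loss of sulfinate gives the quinone methide (a5 C=O, a6=C8b), the ylide carbon adds to C8b and the a5 phenoxide displaces the sulfide at C7b with inversion. The trans ring follows from the anti betaine, C7b (S) is set by the ylide face of the chiral sulfide and C8b (S) follows from the trans closure; this is reagent control, since the C7c/C8c pair is remote.

Step 21
Reactants: 39 the hepta-O-benzyl ether
Product: 40 CNP0325907.1, the (7bS,8bS,7cR,8cR) heptaphenol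
Conditions: BCl3, C6HMe5, CH2Cl2, −78 °C; MeOH
Reagents that add atoms: none
Why: Lewis-acid cleavage of aryl benzyl ethers with pentamethylbenzene as benzyl-cation scavenger; at −78 °C the benzylic aryl-ether bonds C7b–O and C7c–O and the triaryl alkene should survive, which is the reason for carrying benzyl and not methyl ethers.

## Compound list

1 | methyl 4-bromo-3,5-dihydroxybenzoate | COC(=O)c1cc(O)c(Br)c(O)c1 | starting material
2 | methyl 3,5-bis(benzyloxy)-4-bromobenzoate | COC(=O)c1cc(OCc9ccccc9)c(Br)c(OCc9ccccc9)c1 | intermediate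
3 | methyl 3,5-bis(benzyloxy)-4-formylbenzoate | COC(=O)c1cc(OCc9ccccc9)c(C=O)c(OCc9ccccc9)c1 | intermediate
4 | methyl 3,5-bis(benzyloxy)-2-bromo-4-formylbenzoate | COC(=O)c1cc(OCc9ccccc9)c(C=O)c(OCc9ccccc9)c1Br | intermediate
5 | methyl 5-(benzyloxy)-2-bromo-4-formyl-3-hydroxybenzoate | COC(=O)c1cc(OCc9ccccc9)c(C=O)c(O)c1Br | intermediate
6 | 1,3-bis(benzyloxy)-5-bromobenzene | Brc1cc(OCc9ccccc9)cc(OCc9ccccc9)c1 | starting material
7 | [3,5-bis(benzyloxy)phenyl]magnesium bromide | Br[Mg]c1cc(OCc9ccccc9)cc(OCc9ccccc9)c1 | intermediate (not isolated)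
8 | methyl 5-(benzyloxy)-4-{[3,5-bis(benzyloxy)phenyl](hydroxy)methyl}-2-bromo-3-hydroxybenzoate (racemic) | COC(=O)c1cc(OCc9ccccc9)c(C(O)c2cc(OCc9ccccc9)cc(OCc9ccccc9)c2)c(O)c1Br | intermediate (not isolated)
9 | methyl 5-(benzyloxy)-4-{[3,5-bis(benzyloxy)phenyl](4-methylbenzenesulfonyl)methyl}-2-bromo-3-hydroxybenzoate (racemic) | COC(=O)c1cc(OCc9ccccc9)c(C(c2cc(OCc9ccccc9)cc(OCc9ccccc9)c2)S(=O)(=O)c2ccc(C)cc2)c(O)c1Br | intermediate
10 | (1S,4S,5S)-4,7,7-trimethyl-6-thiabicyclo[3.2.1]octane | C[C@H]1CC[C@H]2C[C@@H]1SC2(C)C | starting material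
11 | [4-(benzyloxy)phenyl]methanol | OCc1ccc(OCc9ccccc9)cc1 | starting material
12 | (1S,4S,5S,6S)-6-[4-(benzyloxy)benzyl]-4,7,7-trimethyl-6-thiabicyclo[3.2.1]octan-6-ium tetrafluoroborate | C[C@H]1CC[C@H]2C[C@@H]1[S@+](Cc1ccc(OCc9ccccc9)cc1)C2(C)C.F[B-](F)(F)F | intermediate
13 | methyl 5-(benzyloxy)-4-{[3,5-bis(benzyloxy)phenyl]methylidene}-2-bromo-3-oxocyclohexa-1,5-diene-1-carboxylate (ortho-quinone methide, alkene geometry open) | COC(=O)C1=C(Br)C(=O)C(=Cc2cc(OCc9ccccc9)cc(OCc9ccccc9)c2)C(OCc9ccccc9)=C1 | intermediate (not isolated)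
14 | methyl (2R,3R)-4-(benzyloxy)-2-[4-(benzyloxy)phenyl]-3-[3,5-bis(benzyloxy)phenyl]-7-bromo-2,3-dihydro-1-benzofuran-6-carboxylate | COC(=O)c1cc(OCc9ccccc9)c2c(c1Br)O[C@@H](c1ccc(OCc9ccccc9)cc1)[C@@H]2c1cc(OCc9ccccc9)cc(OCc9ccccc9)c1 | intermediate
15 | 1-[4-(benzyloxy)phenyl]ethan-1-one | CC(=O)c1ccc(OCc9ccccc9)cc1 | starting material
16 | 1-[4-(benzyloxy)phenyl]ethenyl trifluoromethanesulfonate | C=C(OS(=O)(=O)C(F)(F)F)c1ccc(OCc9ccccc9)cc1 | intermediate
17 | chloromagnesium derivative of 14 (MgCl in place of Br on C-7, (2R,3R)) | COC(=O)c1cc(OCc9ccccc9)c2c(c1[Mg]Cl)O[C@@H](c1ccc(OCc9ccccc9)cc1)[C@@H]2c1cc(OCc9ccccc9)cc(OCc9ccccc9)c1 | intermediate (not isolated)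
18 | chlorozinc derivative of 14 (ZnCl in place of Br on C-7, (2R,3R)) | COC(=O)c1cc(OCc9ccccc9)c2c(c1[Zn]Cl)O[C@@H](c1ccc(OCc9ccccc9)cc1)[C@@H]2c1cc(OCc9ccccc9)cc(OCc9ccccc9)c1 | intermediate (not isolated)
19 | methyl (2R,3R)-4-(benzyloxy)-2-[4-(benzyloxy)phenyl]-7-{1-[4-(benzyloxy)phenyl]ethenyl}-3-[3,5-bis(benzyloxy)phenyl]-2,3-dihydro-1-benzofuran-6-carboxylate | COC(=O)c1cc(OCc9ccccc9)c2c(c1C(=C)c1ccc(OCc9ccccc9)cc1)O[C@@H](c1ccc(OCc9ccccc9)cc1)[C@@H]2c1cc(OCc9ccccc9)cc(OCc9ccccc9)c1 | intermediate
20 | (2R,3R)-4-(benzyloxy)-2-[4-(benzyloxy)phenyl]-7-{1-[4-(benzyloxy)phenyl]ethenyl}-3-[3,5-bis(benzyloxy)phenyl]-N-methoxy-N-methyl-2,3-dihydro-1-benzofuran-6-carboxamide | CON(C)C(=O)c1cc(OCc9ccccc9)c2c(c1C(=C)c1ccc(OCc9ccccc9)cc1)O[C@@H](c1ccc(OCc9ccccc9)cc1)[C@@H]2c1cc(OCc9ccccc9)cc(OCc9ccccc9)c1 | intermediate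
21 | but-3-en-1-ylmagnesium bromide | C=CCC[Mg]Br | starting material
22 | 1-[(2R,3R)-4-(benzyloxy)-2-[4-(benzyloxy)phenyl]-7-{1-[4-(benzyloxy)phenyl]ethenyl}-3-[3,5-bis(benzyloxy)phenyl]-2,3-dihydro-1-benzofuran-6-yl]pent-4-en-1-one | C=CCCC(=O)c1cc(OCc9ccccc9)c2c(c1C(=C)c1ccc(OCc9ccccc9)cc1)O[C@@H](c1ccc(OCc9ccccc9)cc1)[C@@H]2c1cc(OCc9ccccc9)cc(OCc9ccccc9)c1 | intermediate
23 | (2R,3R)-4-(benzyloxy)-2,10-bis[4-(benzyloxy)phenyl]-3-[3,5-bis(benzyloxy)phenyl]-2,3,7,8-tetrahydro-6H-cyclohepta[g][1]benzofuran-6-one | c9ccccc9COc1ccc(C2=CCCC(=O)c3cc(OCc9ccccc9)c4c(c32)O[C@@H](c2ccc(OCc9ccccc9)cc2)[C@@H]4c2cc(OCc9ccccc9)cc(OCc9ccccc9)c2)cc1 | intermediate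
24 | trimethylsilyl enol ether of 23 (C8b–OSiMe3, C8b=a6) | c9ccccc9COc1ccc(C2=CCC=C(O[Si](C)(C)C)c3cc(OCc9ccccc9)c4c(c32)O[C@@H](c2ccc(OCc9ccccc9)cc2)[C@@H]4c2cc(OCc9ccccc9)cc(OCc9ccccc9)c2)cc1 | intermediate (not isolated)
25 | 7-bromo derivative of 23 (bromine on a6, both epimers) | c9ccccc9COc1ccc(C2=CCC(Br)C(=O)c3cc(OCc9ccccc9)c4c(c32)O[C@@H](c2ccc(OCc9ccccc9)cc2)[C@@H]4c2cc(OCc9ccccc9)cc(OCc9ccccc9)c2)cc1 | intermediate
26 | trimethylsilyl enol ether of 25 (C8b–OSiMe3, C8b=a6–Br) | c9ccccc9COc1ccc(C2=CCC(Br)=C(O[Si](C)(C)C)c3cc(OCc9ccccc9)c4c(c32)O[C@@H](c2ccc(OCc9ccccc9)cc2)[C@@H]4c2cc(OCc9ccccc9)cc(OCc9ccccc9)c2)cc1 | intermediate (not isolated)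
27 | 7,7-dibromo derivative of 23 | c9ccccc9COc1ccc(C2=CCC(Br)(Br)C(=O)c3cc(OCc9ccccc9)c4c(c32)O[C@@H](c2ccc(OCc9ccccc9)cc2)[C@@H]4c2cc(OCc9ccccc9)cc(OCc9ccccc9)c2)cc1 | intermediate (not isolated)
28 | (2R,3R)-4-(benzyloxy)-2,10-bis[4-(benzyloxy)phenyl]-3-[3,5-bis(benzyloxy)phenyl]-7-bromo-2,3-dihydro-6H-cyclohepta[g][1]benzofuran-6-one (bromobenzotropone) | c9ccccc9COc1ccc(C2=CC=C(Br)C(=O)c3cc(OCc9ccccc9)c4c(c32)O[C@@H](c2ccc(OCc9ccccc9)cc2)[C@@H]4c2cc(OCc9ccccc9)cc(OCc9ccccc9)c2)cc1 | intermediate
29 | methyl (2E)-3-[(trimethylsilyl)oxy]but-2-enoate | C[Si](C)(C)O/C(C)=C/C(=O)OC | starting material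
30 | 1-methoxy-1,3-bis[(trimethylsilyl)oxy]buta-1,3-diene | COC(=CC(=C)O[Si](C)(C)C)O[Si](C)(C)C | intermediate
31 | cis-fused cycloadduct of 28 and 30 (new ring: a1 H, a2 CH2, a3 C(OSiMe3)=a4 H, a5 C(OMe)(OSiMe3), a6 Br; stereoisomers at a1, a5, a6; ring C 7cR,8cR) | c9ccccc9COc1ccc(C2=CC3CC(O[Si](C)(C)C)=CC(OC)(O[Si](C)(C)C)C3(Br)C(=O)c3cc(OCc9ccccc9)c4c(c32)O[C@@H](c2ccc(OCc9ccccc9)cc2)[C@@H]4c2cc(OCc9ccccc9)cc(OCc9ccccc9)c2)cc1 | intermediate (not isolated)
32 | peri-hydroxy dibenzosuberenone with OH on a3 and a5 (C8b ketone, C8a(H)=C7a[4-(benzyloxy)phenyl], benzyloxy on b3, (7cR,8cR)-dihydrofuran with 4-(benzyloxy)phenyl on C7c and 3,5-bis(benzyloxy)phenyl on C8c) | c9ccccc9COc1ccc(C2=Cc3cc(O)cc(O)c3C(=O)c3cc(OCc9ccccc9)c4c(c32)O[C@@H](c2ccc(OCc9ccccc9)cc2)[C@@H]4c2cc(OCc9ccccc9)cc(OCc9ccccc9)c2)cc1 | intermediate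
33 | as 32, with benzyloxy on a3 and free OH on a5 | c9ccccc9COc1ccc(C2=Cc3cc(OCc9ccccc9)cc(O)c3C(=O)c3cc(OCc9ccccc9)c4c(c32)O[C@@H](c2ccc(OCc9ccccc9)cc2)[C@@H]4c2cc(OCc9ccccc9)cc(OCc9ccccc9)c2)cc1 | intermediate
34 | C8b carbinol of 33 (both C8b epimers) | c9ccccc9COc1ccc(C2=Cc3cc(OCc9ccccc9)cc(O)c3C(O)c3cc(OCc9ccccc9)c4c(c32)O[C@@H](c2ccc(OCc9ccccc9)cc2)[C@@H]4c2cc(OCc9ccccc9)cc(OCc9ccccc9)c2)cc1 | intermediate (not isolated)
35 | C8b (4-methylbenzenesulfonyl) derivative (sulfone on C8b, OH on a5; both C8b epimers) | c9ccccc9COc1ccc(C2=Cc3cc(OCc9ccccc9)cc(O)c3C(S(=O)(=O)c3ccc(C)cc3)c3cc(OCc9ccccc9)c4c(c32)O[C@@H](c2ccc(OCc9ccccc9)cc2)[C@@H]4c2cc(OCc9ccccc9)cc(OCc9ccccc9)c2)cc1 | intermediate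
36 | (1R,4R,5R)-4,7,7-trimethyl-6-thiabicyclo[3.2.1]octane | C[C@@H]1CC[C@@H]2C[C@H]1SC2(C)C | starting material
37 | (1R,4R,5R,6R)-6-[4-(benzyloxy)benzyl]-4,7,7-trimethyl-6-thiabicyclo[3.2.1]octan-6-ium tetrafluoroborate | C[C@@H]1CC[C@@H]2C[C@H]1[S@@+](Cc1ccc(OCc9ccccc9)cc1)C2(C)C.F[B-](F)(F)F | intermediate
38 | ortho-quinone methide from 35 (a5 C=O, a6=C8b(H), a1=a2, a3(OBn)=a4) | c9ccccc9COc1ccc(C2=CC3=CC(OCc9ccccc9)=CC(=O)C3=Cc3cc(OCc9ccccc9)c4c(c32)O[C@@H](c2ccc(OCc9ccccc9)cc2)[C@@H]4c2cc(OCc9ccccc9)cc(OCc9ccccc9)c2)cc1 | intermediate (not isolated)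
39 | hepta-O-benzyl ether of the target, (7bS,8bS,7cR,8cR) | c9ccccc9COc1ccc(C2=Cc3cc(OCc9ccccc9)cc4c3[C@H](c3cc(OCc9ccccc9)c5c(c32)O[C@@H](c2ccc(OCc9ccccc9)cc2)[C@@H]5c2cc(OCc9ccccc9)cc(OCc9ccccc9)c2)[C@@H](c2ccc(OCc9ccccc9)cc2)O4)cc1 | intermediate
40 | CNP0325907.1, (7bS,8bS,7cR,8cR) heptaphenol | Oc1ccc(C2=Cc3cc(O)cc4c3[C@H](c3cc(O)c5c(c32)O[C@@H](c2ccc(O)cc2)[C@@H]5c2cc(O)cc(O)c2)[C@@H](c2ccc(O)cc2)O4)cc1 | target

## Step count and risks

Total: 21 steps. Longest linear sequence: 17 steps (1–5, 7, 9–14, 16–18, 20, 21); steps 6, 8, 15 and 19 are side branches.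

Step 16 (key step, proposed method). The most likely failures are:
- lack of cycloaddition, because the a6=a1 bond is part of a delocalised dienone and its β-carbon is a dienyl position;
- conjugate addition without ring closure, followed by loss of bromide in another direction;
- incomplete dehydrobromination, because H and Br are cis in the adduct, so bromine is lost reductively and no arene forms.

The fallback uses known chemistry and brings ring B in preformed. It sets out from 20 and returns at 33. Purchased 3,5-bis(benzyloxy)benzaldehyde is brominated ortho to the formyl group (NBS, MeCN) to 3,5-bis(benzyloxy)-2-bromobenzaldehyde F1, and Wittig methylenation gives 1,5-bis(benzyloxy)-2-bromo-3-ethenylbenzene F2. Bromine–lithium exchange (n-BuLi, THF, −78 °C) and acylation by 20 should give the diaryl ketone F3. Ring-closing metathesis of its two vinyl groups should form C7a=C8a and give the per-O-benzyl dibenzosuberenone F4. MgBr2·OEt2 should then remove only the benzyl group peri to the ketone and give 33.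

Step 20. The most likely failures are poor facial discrimination at C8b (a mismatched pairing of the chiral ylide with the remote C7c/C8c pair), O-alkylation of the a5 phenoxide by the sulfonium salt, and sluggish addition because the quinone methide is stabilised as a hydroxy-dibenzotropylium. The first two risks also apply, to a lesser degree, to step 7. The fallback sets out from 33 and returns at 39. [4-(Benzyloxy)benzyl]magnesium chloride F5 (from the purchased chloride and Mg) is added in excess to the C8b ketone to give the tertiary carbinol F6. Acid-catalysed dehydration gives the exocyclic alkene F7 (C8b=C7b). Brønsted-acid-mediated addition of the a5 phenol across this alkene should close the trans dihydrofuran under thermodynamic control. Without reagent control the two trans diastereomers (they differ in their relation to ring C) would have to be separated to reach 39.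

Step 12. The most likely failure is that the ruthenium alkylidene does not engage the crowded 1,1-diarylethylene, so that dimerisation through the terminal alkene or alkene migration takes over. The fallback closes the ring at C8b–a6; it sets out from 14 and returns at 23.
- Methyl 5-[4-(benzyloxy)phenyl]-5-oxopentanoate F8 is made by palladium-catalysed acylation of 4-(benzyloxy)phenylboronic acid with methyl 5-chloro-5-oxopentanoate.
- F8 is converted into its (Z)-enol triflate F9 (KN(SiMe3)2, PhNTf2).
- The arylzinc 18 from 14 is coupled with F9 (retention) to the (Z)-diester F10.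
- Dieckmann condensation (LiN(SiMe3)2, THF) gives the β-keto ester F11.
- Dealkoxycarbonylation (LiCl, wet DMSO, 130 °C) gives 23.

Step 14. The most likely failure is competing bromination of the 3,5-bis(benzyloxy)phenyl ring or of the C7a=C8a bond, because the bromo silyl enol ether is a weaker nucleophile than the one of step 13; DBU may also remove bromine reductively. The fallback sets out from 25 and returns at 28. The lithium enolate of 25 is selenenylated (PhSeBr, −78 °C) to the α-bromo-α-(phenylselanyl) ketone F12. Oxidation (H2O2, pyridine, 0 °C) and syn elimination of the selenoxide towards a1 give 28 without a second electrophilic bromination.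

Step 4. The most likely failure is cleavage of the other ortho benzyl ether, or of both. The fallback sets out from 3 and returns at 5. Mono-debenzylation of symmetric 3 (BCl3, 1 equiv, −78 °C) has no regiochemical choice and gives methyl 3-(benzyloxy)-4-formyl-5-hydroxybenzoate F13. Amine-mediated ortho-bromination of the phenol (NBS, iPr2NH cat., CH2Cl2) then gives 5.

## Further compounds

F1 | step 16 | 3,5-bis(benzyloxy)-2-bromobenzaldehyde | O=Cc1cc(OCc9ccccc9)cc(OCc9ccccc9)c1Br
F2 | step 16 | 1,5-bis(benzyloxy)-2-bromo-3-ethenylbenzene | C=Cc1cc(OCc9ccccc9)cc(OCc9ccccc9)c1Br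
F3 | step 16 | [2,4-bis(benzyloxy)-6-ethenylphenyl][(2R,3R)-4-(benzyloxy)-2-[4-(benzyloxy)phenyl]-7-{1-[4-(benzyloxy)phenyl]ethenyl}-3-[3,5-bis(benzyloxy)phenyl]-2,3-dihydro-1-benzofuran-6-yl]methanone | C=Cc1cc(OCc9ccccc9)cc(OCc9ccccc9)c1C(=O)c1cc(OCc9ccccc9)c2c(c1C(=C)c1ccc(OCc9ccccc9)cc1)O[C@@H](c1ccc(OCc9ccccc9)cc1)[C@@H]2c1cc(OCc9ccccc9)cc(OCc9ccccc9)c1
F4 | step 16 | per-O-benzyl dibenzosuberenone (as 33, with benzyloxy on a5) | c9ccccc9COc1ccc(C2=Cc3cc(OCc9ccccc9)cc(OCc9ccccc9)c3C(=O)c3cc(OCc9ccccc9)c4c(c32)O[C@@H](c2ccc(OCc9ccccc9)cc2)[C@@H]4c2cc(OCc9ccccc9)cc(OCc9ccccc9)c2)cc1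
F5 | step 20 | [4-(benzyloxy)benzyl]magnesium chloride | Cl[Mg]Cc1ccc(OCc9ccccc9)cc1
F6 | step 20 | C8b tertiary carbinol of 33 carrying a 4-(benzyloxy)benzyl group on C8b (both C8b epimers) | c9ccccc9COc1ccc(C2=Cc3cc(OCc9ccccc9)cc(O)c3C(O)(Cc3ccc(OCc9ccccc9)cc3)c3cc(OCc9ccccc9)c4c(c32)O[C@@H](c2ccc(OCc9ccccc9)cc2)[C@@H]4c2cc(OCc9ccccc9)cc(OCc9ccccc9)c2)cc1
F7 | step 20 | exocyclic alkene from F6 (C8b=C7b(H)[4-(benzyloxy)phenyl], geometry open) | c9ccccc9COc1ccc(C2=Cc3cc(OCc9ccccc9)cc(O)c3C(=Cc3ccc(OCc9ccccc9)cc3)c3cc(OCc9ccccc9)c4c(c32)O[C@@H](c2ccc(OCc9ccccc9)cc2)[C@@H]4c2cc(OCc9ccccc9)cc(OCc9ccccc9)c2)cc1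
F8 | step 12 | methyl 5-[4-(benzyloxy)phenyl]-5-oxopentanoate | COC(=O)CCCC(=O)c1ccc(OCc9ccccc9)cc1
F9 | step 12 | methyl (4Z)-5-[4-(benzyloxy)phenyl]-5-{[(trifluoromethyl)sulfonyl]oxy}pent-4-enoate | COC(=O)CC/C=C(\OS(=O)(=O)C(F)(F)F)c1ccc(OCc9ccccc9)cc1
F10 | step 12 | methyl (2R,3R)-4-(benzyloxy)-2-[4-(benzyloxy)phenyl]-7-[(1Z)-1-[4-(benzyloxy)phenyl]-5-methoxy-5-oxopent-1-en-1-yl]-3-[3,5-bis(benzyloxy)phenyl]-2,3-dihydro-1-benzofuran-6-carboxylate | COC(=O)CC/C=C(\c1c(C(=O)OC)cc(OCc9ccccc9)c2c1O[C@@H](c1ccc(OCc9ccccc9)cc1)[C@@H]2c1cc(OCc9ccccc9)cc(OCc9ccccc9)c1)c1ccc(OCc9ccccc9)cc1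
F11 | step 12 | 7-(methoxycarbonyl) derivative of 23 (β-keto ester, ester on a6, epimers) | c9ccccc9COc1ccc(C2=CCC(C(=O)OC)C(=O)c3cc(OCc9ccccc9)c4c(c32)O[C@@H](c2ccc(OCc9ccccc9)cc2)[C@@H]4c2cc(OCc9ccccc9)cc(OCc9ccccc9)c2)cc1
F12 | step 14 | 7-bromo-7-(phenylselanyl) derivative of 23 (epimers at a6) | c9ccccc9COc1ccc(C2=CCC(Br)([Se]c3ccccc3)C(=O)c3cc(OCc9ccccc9)c4c(c32)O[C@@H](c2ccc(OCc9ccccc9)cc2)[C@@H]4c2cc(OCc9ccccc9)cc(OCc9ccccc9)c2)cc1
F13 | step 4 | methyl 3-(benzyloxy)-4-formyl-5-hydroxybenzoate | COC(=O)c1cc(O)c(C=O)c(OCc9ccccc9)c1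
A1 | alternative 1 | (2R)-7-(benzyloxy)-5-methoxy-2-(4-methoxyphenyl)-2,3-dihydro-4H-chromen-4-one | O=C1C[C@H](c2ccc(OC)cc2)Oc2cc(OCc3ccccc3)cc(OC)c12
A2 | alternative 1 | methyl (2R,3R)-6-(benzyloxy)-4-methoxy-2-(4-methoxyphenyl)-2,3-dihydro-1-benzofuran-3-carboxylate | c1(OCc3ccccc3)cc(OC)c2c(c1)O[C@@H](c1ccc(OC)cc1)[C@@H]2C(=O)OC
A3 | alternative 2 | 3-{(Z)-2-[(2R,3R)-3-(3,5-dimethoxyphenyl)-4-methoxy-2-(4-methoxyphenyl)-6-[(E)-2-(4-methoxyphenyl)ethenyl]-2,3-dihydro-1-benzofuran-7-yl]-2-(4-methoxyphenyl)ethenyl}-2-iodo-5-methoxyphenol | COc1ccc(cc1)/C=C/c1cc(OC)c2c(c1C(=C/c1cc(OC)cc(O)c1I)\c1ccc(OC)cc1)O[C@@H](c1ccc(OC)cc1)[C@@H]2c1cc(OC)cc(OC)c1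
A4 | alternative 2 | hepta-O-methyl ether of the target, (7bS,8bS,7cR,8cR) | COc1ccc(C2=Cc3cc(OC)cc4c3[C@H](c3cc(OC)c5c(c32)O[C@@H](c2ccc(OC)cc2)[C@@H]5c2cc(OC)cc(OC)c2)[C@@H](c2ccc(OC)cc2)O4)cc1
A5 | alternative 3 | (2R,3R)-3-(3,5-dimethoxyphenyl)-4-methoxy-2-(4-methoxyphenyl)-7-(trimethylsilyl)-2,3-dihydro-1-benzofuran-6-yl trifluoromethanesulfonate | C[Si](C)(C)c1c(OS(=O)(=O)C(F)(F)F)cc(OC)c2c1O[C@@H](c1ccc(OC)cc1)[C@@H]2c1cc(OC)cc(OC)c1
A6 | alternative 3 | methyl 5-methoxy-7-(methoxymethoxy)-2-oxo-2,3-dihydro-1H-indene-1-carboxylate | COC(=O)C1C(=O)Cc2cc(OC)cc(OCOC)c21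
A7 | alternative 3 | seven-membered keto ester carrying the (7cR,8cR) ring-C dihydrofuran (ester on C8b, ketone at C7a; C8b epimers) | COC(=O)C1c2c(cc(OC)cc2OCOC)CC(=O)c2c1cc(OC)c1c2O[C@@H](c2ccc(OC)cc2)[C@@H]1c1cc(OC)cc(OC)c1
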